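**Plan**
- Retrosynthesis: the C5–allyl bond is cut first (dearomative ortho-C-allylation of a 2,6-dimethoxyphenol), then the C2–C3 bond of the dihydrofuran ring (intramolecular carbene C–H insertion), then the O1–CH2Ar ether bond and the C7a–O bond (Williamson ether synthesis; bromination/hydroxylation of acetosyringone).
- Forward: the benzene ring is bought as acetosyringone and completed (steps 1–4), the dihydrofuran ring is closed on it (steps 5–6), the 2,3-relationship is equilibrated to trans (step 7), the benzyl helper is removed (step 8), and the six-membered ring is dearomatised last to the 6-allyl-6-methoxycyclohexa-2,4-dienone (step 9).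
- Enabling feature: in the ring O1–C2–C3–C3a–C7a, C3 is benzylic to C3a and can carry a carbene derived from the acetyl group. C2 is a CH2 that is bound to O1, benzylic to the trimethoxyphenyl ring, and held 1,5 to C3 across the C3a–C7a edge of the benzene ring.
- Stereochemistry: C3 from the chiral dirhodium carboxylate (step 6, C2 arrives cis), C2 from acid equilibration to the trans isomer (step 7), C5 from the chiral palladium ligand (step 9). Helpers are the hydrazone nitrogen (lost as N2) and the benzyl ether on the C6 oxygen (removed in step 8).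

Key step: step 6

Assumption: the sense of induction of Rh2(S-PTAD)4 (3S) and of the (R,R) bisphosphine ligand (5R) is taken by analogy; if either proves opposite, the mirror-image catalyst or ligand is used without other change.

**Route**

Step 1
Reactants: 1 acetosyringone, 1-(4-hydroxy-3,5-dimethoxyphenyl)ethan-1-one; 2 benzyl bromide
Product: 3 1-[4-(benzyloxy)-3,5-dimethoxyphenyl]ethan-1-one
Conditions: BnBr, K2CO3, DMF, 60 °C
Reagents that add atoms: benzyl bromide, BrCc1ccccc1
Why: Williamson etherification of the only acidic OH masks the future C6 phenol as an ether that should survive bromination, hydroxide, hydrazine, MnO2, the rhodium carbene and acid.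

Step 2
Reactants: 3 1-[4-(benzyloxy)-3,5-dimethoxyphenyl]ethan-1-one; 4 N-bromosuccinimide
Product: 5 1-[4-(benzyloxy)-2-bromo-3,5-dimethoxyphenyl]ethan-1-one
Conditions: NBS, MeCN, rt, dark
Reagents that add atoms: N-bromosuccinimide, O=C1CCC(=O)N1Br
Why: electrophilic aromatic bromination in a polar non-radical medium should attack the ring position ortho to one OMe and para to the other, and the two free positions are equivalent by symmetry, so only one regioisomer can form.

Step 3
Reactants: 5 1-[4-(benzyloxy)-2-bromo-3,5-dimethoxyphenyl]ethan-1-one; 6 lithium hydroxide monohydrate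
Product: 7 1-[4-(benzyloxy)-2-hydroxy-3,5-dimethoxyphenyl]ethan-1-one
Conditions: CuI (cat.), N,N'-bis(4-hydroxy-2,6-dimethylphenyl)oxalamide (cat.), LiOH·H2O, DMSO/H2O, 80 °C; then aq. HCl
Reagents that add atoms: lithium hydroxide monohydrate, [Li+].[OH-].O
Why: copper-catalysed Ullmann-type hydroxylation of an aryl bromide, assisted by the ortho acetyl group, should install the oxygen that becomes O1.

Step 4
Reactants: 7 1-[4-(benzyloxy)-2-hydroxy-3,5-dimethoxyphenyl]ethan-1-one; 8 5-(chloromethyl)-1,2,3-trimethoxybenzene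
Product: 9 1-{4-(benzyloxy)-3,5-dimethoxy-2-[(3,4,5-trimethoxyphenyl)methoxy]phenyl}ethan-1-one
Conditions: K2CO3, DMF, 60 °C
Reagents that add atoms: 5-(chloromethyl)-1,2,3-trimethoxybenzene, COc1cc(CCl)cc(OC)c1OC
Why: Williamson etherification of the hydrogen-bonded ortho-hydroxy ketone with a reactive benzylic chloride should form the O1–CH2Ar bond and place the future C2 next to the acetyl group.

Step 5
Reactants: 9 1-{4-(benzyloxy)-3,5-dimethoxy-2-[(3,4,5-trimethoxyphenyl)methoxy]phenyl}ethan-1-one; 10 hydrazine monohydrate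
Product: 11 {1-[4-(benzyloxy)-3,5-dimethoxy-2-[(3,4,5-trimethoxyphenyl)methoxy]phenyl]ethylidene}hydrazine (E/Z mixture, used as such)
Conditions: N2H4·H2O (excess), AcOH (cat.), EtOH, 80 °C
Reagents that add atoms: hydrazine monohydrate, NN.O
Why: condensation of the aryl methyl ketone with excess hydrazine should give the free hydrazone, the storable precursor of the diazo compound, with azine formation suppressed by the excess.

Step 6
Reactants: 11 {1-[4-(benzyloxy)-3,5-dimethoxy-2-[(3,4,5-trimethoxyphenyl)methoxy]phenyl]ethylidene}hydrazine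
Product: 13 (2R,3S)-6-(benzyloxy)-5,7-dimethoxy-3-methyl-2-(3,4,5-trimethoxyphenyl)-2,3-dihydro-1-benzofuran (2,3-cis), via diazoalkane 12 (not isolated)
Conditions: MnO2, CH2Cl2, 0 °C; filtration into Rh2(S-PTAD)4 (1 mol%), CH2Cl2, 0 °C to rt
Reagents that add atoms: none
Why: MnO2 dehydrogenates the hydrazone to the aryl(methyl)diazomethane 12, from which Rh2(S-PTAD)4 expels N2 to give a donor/donor rhodium carbene at the future C3; the carbene takes hydride from the ether CH2, which is both α to O1 and benzylic to the trimethoxyphenyl ring, and the resulting carbanion/oxocarbenium pair collapses at once to the C2–C3 bond, an asynchronous 1,5-C–H insertion. The closest known reaction type is the enantioselective intramolecular C–H insertion of donor/donor rhodium carbenes made from ortho-(benzyloxy)aryl ketone hydrazones, which gives 2,3-cis-dihydrobenzofurans. The dihydrofuran ring closes in a 5-exo sense through a six-centre transition state (C3, C3a, C7a, O1, C2, H). C3 is set by the chiral carboxylate wall of the catalyst, which exposes one face of the carbene, and C2 by the compact transition state in which the aryl group on the reacting CH2 points away from the catalyst and so ends cis to the methyl group. The step needs insertion to outrun 1,2-hydride shift from the methyl group and azine formation; the strongly hydridic, 1,5-placed C–H bond and low temperature should secure this, and the OMe and OBn C–H bonds are out of geometric reach.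

Step 7
Reactants: 13 (2R,3S)-6-(benzyloxy)-5,7-dimethoxy-3-methyl-2-(3,4,5-trimethoxyphenyl)-2,3-dihydro-1-benzofuran
Product: 14 (2S,3S)-6-(benzyloxy)-5,7-dimethoxy-3-methyl-2-(3,4,5-trimethoxyphenyl)-2,3-dihydro-1-benzofuran (2,3-trans)
Conditions: CF3CO2H, CH2Cl2 (dilute), rt
Reagents that add atoms: none
Why: the acid should reversibly ionise the benzylic C2–O1 bond to a 3,4,5-trimethoxybenzyl cation that recloses to the more stable 2,3-trans ring, a thermodynamic epimerisation at C2 that leaves C3 untouched.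

Step 8
Reactants: 14 (2S,3S)-6-(benzyloxy)-5,7-dimethoxy-3-methyl-2-(3,4,5-trimethoxyphenyl)-2,3-dihydro-1-benzofuran
Product: 15 (2S,3S)-5,7-dimethoxy-3-methyl-2-(3,4,5-trimethoxyphenyl)-2,3-dihydro-1-benzofuran-6-ol
Conditions: H2 (1 atm), Pd/C, EtOAc, rt
Reagents that add atoms: none
Why: hydrogenolysis of the primary aryl benzyl ether should be much faster than cleavage of the ring C2–O1 bond and frees the phenol flanked by two OMe groups.

Step 9
Reactants: 15 (2S,3S)-5,7-dimethoxy-3-methyl-2-(3,4,5-trimethoxyphenyl)-2,3-dihydro-1-benzofuran-6-ol; 16 allyl methyl carbonate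
Product: 17 (2S,3S,5R)-5,7-dimethoxy-3-methyl-5-(prop-2-en-1-yl)-2-(3,4,5-trimethoxyphenyl)-2,3-dihydro-1-benzofuran-6(5H)-one (target)
Conditions: Pd2(dba)3 (2.5 mol%), (1R,2R)-N,N'-bis[2-(diphenylphosphino)benzoyl]cyclohexane-1,2-diamine (7.5 mol%), toluene, 0 °C
Reagents that add atoms: allyl methyl carbonate, C=CCOC(=O)OC
Why: Proposed new method: zerovalent palladium ionises the carbonate to a cationic π-allyl complex and methoxide, which deprotonates the phenol; the ion-paired phenoxide is expected to attack the allyl terminus with its ortho carbon C5 (the less hindered of the two OMe-bearing ortho carbons, flanked by C4–H) inside the chiral pocket of the ligand, which selects the face at C5 independently of the remote C2 and C3 centres, and the run is held at 0 °C so that neither an aryl allyl ether nor the dienone product (a vinylogous ester) re-ionises or undergoes [3,3] shifts; the closest known reaction type is the palladium-catalysed intermolecular asymmetric allylic dearomatisation of 1-substituted 2-naphthols.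

**Compound list**

1 | acetosyringone, 1-(4-hydroxy-3,5-dimethoxyphenyl)ethan-1-one | CC(=O)c1cc(OC)c(O)c(OC)c1 | starting material
2 | benzyl bromide | BrCc1ccccc1 | starting material
3 | 1-[4-(benzyloxy)-3,5-dimethoxyphenyl]ethan-1-one | CC(=O)c1cc(OC)c(OCc2ccccc2)c(OC)c1 | intermediate
4 | N-bromosuccinimide | O=C1CCC(=O)N1Br | starting material
5 | 1-[4-(benzyloxy)-2-bromo-3,5-dimethoxyphenyl]ethan-1-one | CC(=O)c1cc(OC)c(OCc2ccccc2)c(OC)c1Br | intermediate
6 | lithium hydroxide monohydrate | [Li+].[OH-].O | starting material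
7 | 1-[4-(benzyloxy)-2-hydroxy-3,5-dimethoxyphenyl]ethan-1-one | CC(=O)c1cc(OC)c(OCc2ccccc2)c(OC)c1O | intermediate
8 | 5-(chloromethyl)-1,2,3-trimethoxybenzene | COc1cc(CCl)cc(OC)c1OC | starting material
9 | 1-{4-(benzyloxy)-3,5-dimethoxy-2-[(3,4,5-trimethoxyphenyl)methoxy]phenyl}ethan-1-one | CC(=O)c1cc(OC)c(OCc2ccccc2)c(OC)c1OCc1cc(OC)c(OC)c(OC)c1 | intermediate
10 | hydrazine monohydrate | NN.O | starting material
11 | {1-[4-(benzyloxy)-3,5-dimethoxy-2-[(3,4,5-trimethoxyphenyl)methoxy]phenyl]ethylidene}hydrazine | CC(=NN)c1cc(OC)c(OCc2ccccc2)c(OC)c1OCc1cc(OC)c(OC)c(OC)c1 | intermediate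
12 | 3-(benzyloxy)-1-(1-diazoethyl)-2,4-dimethoxy-6-... written from the ring: 4-(benzyloxy)-1-(1-diazoethyl)-3,5-dimethoxy-2-[(3,4,5-trimethoxyphenyl)methoxy]benzene | CC(=[N+]=[N-])c1cc(OC)c(OCc2ccccc2)c(OC)c1OCc1cc(OC)c(OC)c(OC)c1 | intermediate
13 | (2R,3S)-6-(benzyloxy)-5,7-dimethoxy-3-methyl-2-(3,4,5-trimethoxyphenyl)-2,3-dihydro-1-benzofuran (cis) | COc1cc2c(c(OC)c1OCc1ccccc1)O[C@@H](c1cc(OC)c(OC)c(OC)c1)[C@H]2C | intermediate
14 | (2S,3S)-6-(benzyloxy)-5,7-dimethoxy-3-methyl-2-(3,4,5-trimethoxyphenyl)-2,3-dihydro-1-benzofuran (trans) | COc1cc2c(c(OC)c1OCc1ccccc1)O[C@H](c1cc(OC)c(OC)c(OC)c1)[C@H]2C | intermediate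
15 | (2S,3S)-5,7-dimethoxy-3-methyl-2-(3,4,5-trimethoxyphenyl)-2,3-dihydro-1-benzofuran-6-ol | COc1cc2c(c(OC)c1O)O[C@H](c1cc(OC)c(OC)c(OC)c1)[C@H]2C | intermediate
16 | allyl methyl carbonate | C=CCOC(=O)OC | starting material
17 | (2S,3S,5R)-5,7-dimethoxy-3-methyl-5-(prop-2-en-1-yl)-2-(3,4,5-trimethoxyphenyl)-2,3-dihydro-1-benzofuran-6(5H)-one | C=CC[C@@]1(OC)C=C2C(=C(OC)C1=O)O[C@H](c1cc(OC)c(OC)c(OC)c1)[C@H]2C | target

**Summary**

Total step count: 9. Longest linear sequence: 9 steps (1 to 17).

Steps most likely to fail: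

1. Step 9 (Proposed new method). What may go wrong: O-allylation outcompeting C-allylation, attack at C7 instead of C5, poor facial selectivity at C5, or re-ionisation of the dienone by the catalyst. Fallback with known chemistry: it sets out from 15, which is deprotonated with NaH in toluene and treated with allyl bromide at 0 °C to rt. This is the kinetic ortho-C-alkylation of a 2,6-disubstituted sodium phenoxide held as a tight aggregate in a non-polar solvent, a known route to 6-allylcyclohexa-2,4-dienones. It should give 17 together with its C5 epimer, (2S,3S,5S)-5,7-dimethoxy-3-methyl-5-(prop-2-en-1-yl)-2-(3,4,5-trimethoxyphenyl)-2,3-dihydro-1-benzofuran-6(5H)-one F1. The two diastereomers are separated by chromatography below room temperature, and the route is rejoined at 17. This fallback does not control C5; it relies on separation.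

2. Step 6. What may go wrong: 1,2-hydride shift of the carbene to a vinylarene, azine formation from the diazo compound, or insufficient facial selectivity. Fallback through a donor/acceptor carbene: it sets out from 9. Oxidative 1,2-aryl shift (PhI(OAc)2, HC(OMe)3, MeOH, cat. H2SO4) should give methyl 2-{4-(benzyloxy)-3,5-dimethoxy-2-[(3,4,5-trimethoxyphenyl)methoxy]phenyl}acetate F2. Diazo transfer (4-acetamidobenzenesulfonyl azide, DBU, MeCN) should give methyl 2-diazo-2-{4-(benzyloxy)-3,5-dimethoxy-2-[(3,4,5-trimethoxyphenyl)methoxy]phenyl}acetate F3. Rh2(R-PTTL)4-catalysed 1,5-C–H insertion, a well-known entry to cis-2-aryl-2,3-dihydrobenzofuran-3-carboxylates, should give methyl (2S,3R)-6-(benzyloxy)-5,7-dimethoxy-2-(3,4,5-trimethoxyphenyl)-2,3-dihydro-1-benzofuran-3-carboxylate F4 with C2 fixed by the catalyst. NaOMe in MeOH should epimerise C3 to methyl (2S,3S)-6-(benzyloxy)-5,7-dimethoxy-2-(3,4,5-trimethoxyphenyl)-2,3-dihydro-1-benzofuran-3-carboxylate F5. LiAlH4 should give [(2S,3R)-6-(benzyloxy)-5,7-dimethoxy-2-(3,4,5-trimethoxyphenyl)-2,3-dihydro-1-benzofuran-3-yl]methanol F6, and TsCl in pyridine should give [(2S,3R)-6-(benzyloxy)-5,7-dimethoxy-2-(3,4,5-trimethoxyphenyl)-2,3-dihydro-1-benzofuran-3-yl]methyl 4-methylbenzenesulfonate F7. LiBHEt3 in THF should then reduce the tosylate to the methyl group, and the route is rejoined at 14, so step 7 is no longer needed.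

3. Step 3. What may go wrong: slow coupling at the doubly ortho-substituted bromide and base-induced self-condensation of the methyl ketone. Fallback by borylation and oxidation: it sets out from 5. Miyaura borylation (B2pin2, Pd(dppf)Cl2, KOAc, dioxane, 90 °C) should give 1-[4-(benzyloxy)-3,5-dimethoxy-2-(4,4,5,5-tetramethyl-1,3,2-dioxaborolan-2-yl)phenyl]ethan-1-one F8. Mild oxidation (NaBO3·4H2O, THF/H2O, rt) should then give the phenol, and the route is rejoined at 7.

Further compounds
F1 | step 9 | (2S,3S,5S)-5,7-dimethoxy-3-methyl-5-(prop-2-en-1-yl)-2-(3,4,5-trimethoxyphenyl)-2,3-dihydro-1-benzofuran-6(5H)-one | C=CC[C@]1(OC)C=C2C(=C(OC)C1=O)O[C@H](c1cc(OC)c(OC)c(OC)c1)[C@H]2C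
F2 | step 6 | methyl 2-{4-(benzyloxy)-3,5-dimethoxy-2-[(3,4,5-trimethoxyphenyl)methoxy]phenyl}acetate | COC(=O)Cc1cc(OC)c(OCc2ccccc2)c(OC)c1OCc1cc(OC)c(OC)c(OC)c1
F3 | step 6 | methyl 2-diazo-2-{4-(benzyloxy)-3,5-dimethoxy-2-[(3,4,5-trimethoxyphenyl)methoxy]phenyl}acetate | COC(=O)C(=[N+]=[N-])c1cc(OC)c(OCc2ccccc2)c(OC)c1OCc1cc(OC)c(OC)c(OC)c1
F4 | step 6 | methyl (2S,3R)-6-(benzyloxy)-5,7-dimethoxy-2-(3,4,5-trimethoxyphenyl)-2,3-dihydro-1-benzofuran-3-carboxylate | COc1cc2c(c(OC)c1OCc1ccccc1)O[C@H](c1cc(OC)c(OC)c(OC)c1)[C@@H]2C(=O)OC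
F5 | step 6 | methyl (2S,3S)-6-(benzyloxy)-5,7-dimethoxy-2-(3,4,5-trimethoxyphenyl)-2,3-dihydro-1-benzofuran-3-carboxylate | COc1cc2c(c(OC)c1OCc1ccccc1)O[C@H](c1cc(OC)c(OC)c(OC)c1)[C@H]2C(=O)OC
F6 | step 6 | [(2S,3R)-6-(benzyloxy)-5,7-dimethoxy-2-(3,4,5-trimethoxyphenyl)-2,3-dihydro-1-benzofuran-3-yl]methanol | COc1cc2c(c(OC)c1OCc1ccccc1)O[C@H](c1cc(OC)c(OC)c(OC)c1)[C@H]2CO
F7 | step 6 | [(2S,3R)-6-(benzyloxy)-5,7-dimethoxy-2-(3,4,5-trimethoxyphenyl)-2,3-dihydro-1-benzofuran-3-yl]methyl 4-methylbenzenesulfonate | COc1cc2c(c(OC)c1OCc1ccccc1)O[C@H](c1cc(OC)c(OC)c(OC)c1)[C@H]2COS(=O)(=O)c1ccc(C)cc1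
F8 | step 3 | 1-[4-(benzyloxy)-3,5-dimethoxy-2-(4,4,5,5-tetramethyl-1,3,2-dioxaborolan-2-yl)phenyl]ethan-1-one | CC(=O)c1cc(OC)c(OCc2ccccc2)c(OC)c1B1OC(C)(C)C(C)(C)O1
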